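**Assumption:** drimane numbering is used for all decalins (ring A = C1–C5, C10; ring B = C5–C10; C11 = CH2O on C9; C12 = CH3 on C8; α = face of H-5, β = face of the C10 methyl). The target is (5R,9R,10S), i.e. 5α-H, 10β-CH3, 9β-H with the CH2OAr group α.

**Retrosynthetic overview**
1. Target 18 ⇒ allylic diazene 17: a suprafacial [1,5]-sigmatropic H shift (loss of N2) forms the C9–H bond, sets C9 and places the alkene at C7=C8.
2. The diazene comes from the C7 tosylhydrazone of enedione 14, made by [3,3]-sigmatropic chromate transposition of tertiary allylic alcohol 11.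
3. 11 ⇒ umbelliferone 10 + spiro-epoxide 9 ⇒ bicyclic enone 7.
4. Ring A of 7 is closed last (C3–C4 bond) by hydrogen-atom-transfer radical cyclisation of keto-aldehyde 6.
5. 6 ⇒ (R)-carvone 1, which supplies all of ring B, C5, C12 and C4 with both its methyls; C10 is set by alkylation anti to the isopropenyl group.

**Step 1**
Reactants: 1 (R)-(−)-carvone
Product: 3 6-methylcarvone (C6 epimer mixture), via lithium dienolate 2 (not isolated)
Conditions: LiN(i-Pr)2 (1.1 equiv), THF, −78 °C; MeI, −78 → 0 °C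
Reagents that add atoms: iodomethane, CI
Why: Kinetic α'-deprotonation of the enone gives the cross-conjugated lithium dienolate, which is C-methylated (enolate alkylation); the new centre need not be controlled because it is re-enolised in step 2.

**Step 2**
Reactants: 3 6-methylcarvone
Product: 5 (5S,6S)-6-allyl-6-methylcarvone, via lithium enolate 4 (not isolated)
Conditions: LiN(i-Pr)2 (1.2 equiv), THF, −78 °C; allyl bromide, −78 °C → rt
Reagents that add atoms: allyl bromide, C=CCBr
Why: Enolate alkylation of the tetrasubstituted enolate occurs on the face opposite the adjacent isopropenyl group, so the allyl chain (future C1–C3) ends trans to it and the methyl (future C10–CH3) cis, which fixes C10 from the bought C5 centre.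

**Step 3**
Reactants: 5 (5S,6S)-6-allyl-6-methylcarvone
Product: 6 keto-aldehyde 3-[(1S,6S)-1,3-dimethyl-2-oxo-6-(prop-1-en-2-yl)cyclohex-3-en-1-yl]propanal
Conditions: PdCl2(PhCN)2 (10 mol %), CuCl2·2H2O (10 mol %), AgNO2 (5 mol %), O2 (1 atm), t-BuOH/MeNO2 15:1, rt
Reagents that add atoms: dioxygen, O=O
Why: The nitrite-modified, aldehyde-selective (anti-Markovnikov) Wacker oxidation touches only the monosubstituted alkene, the isopropenyl and enone alkenes being poor substrates for palladium.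

**Step 4**
Reactants: 6 keto-aldehyde
Product: 7 3ξ-hydroxy-11-nordrim-7-en-9-one (5α-H, 10β-CH3)
Conditions: Fe(acac)3 (30 mol %), PhSiH3 (2.5 equiv), EtOH, 60 °C
Reagents that add atoms: none
Why: Metal-hydride hydrogen-atom transfer (Mukaiyama-type) to the isopropenyl group gives the tertiary C4 radical, which adds 6-exo to the aldehyde carbon and closes ring A with its gem-dimethyl group; the trans ring fusion follows from the pre-set C5 and C10 centres, and the C3 carbinol configuration is irrelevant because it is oxidised in step 7.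

**Step 5**
Reactants: 7 3ξ-hydroxy-11-nordrim-7-en-9-one
Product: 9 9,11-epoxydrim-7-en-3ξ-ol, via sulfonium betaine 8 (not isolated)
Conditions: Me3S+ I− (3 equiv), n-BuLi (3 equiv), THF, −10 °C → rt
Reagents that add atoms: trimethylsulfonium iodide (as its methylide), C[S+](C)C.[I-]
Why: Corey–Chaykovsky epoxidation: the small sulfonium ylide adds 1,2 to the hindered enone carbonyl from the α face (anti to the axial C10 methyl) and the betaine closes to the oxirane; the C9 configuration is erased in step 7.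

**Step 6**
Reactants: 9 9,11-epoxydrim-7-en-3ξ-ol; 10 umbelliferone (7-hydroxycoumarin)
Product: 11 7-[(3ξ,9β-dihydroxydrim-7-en-11-yl)oxy]coumarin
Conditions: Cs2CO3 (1.5 equiv), DMF, 100 °C
Reagents that add atoms: none
Why: SN2 opening of the oxirane at its CH2 terminus by the caesium phenoxide installs the complete aryl ether and leaves a tertiary allylic alcohol at C9.

**Step 7**
Reactants: 11 7-[(3ξ,9β-dihydroxydrim-7-en-11-yl)oxy]coumarin
Product: 14 11-(umbelliferon-7-yloxy)drim-8-ene-3,7-dione, via C9 chromate ester 12 (not isolated), via C7 chromate ester 13 (not isolated)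
Conditions: pyridinium chlorochromate (C5H5NH)[CrO3Cl] (4 equiv), 4 Å MS, CH2Cl2, rt
Reagents that add atoms: pyridinium chlorochromate, [O-][Cr](=O)(=O)Cl.c1cc[nH+]cc1
Why: Dauben–Babler oxidative transposition: the tertiary allylic chromate ester undergoes a [3,3]-sigmatropic shift of oxygen from C9 to C7 and is then oxidised to the enone, while the same reagent oxidises the C3 carbinol to the ketone.

**Step 8**
Reactants: 14 11-(umbelliferon-7-yloxy)drim-8-ene-3,7-dione
Product: 15 C7 tosylhydrazone of 14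
Conditions: TsNHNH2 (1.05 equiv), EtOH, rt
Reagents that add atoms: p-toluenesulfonyl hydrazide, Cc1ccc(cc1)S(=O)(=O)NN
Why: Hydrazone condensation takes place at the unhindered enone carbonyl, the C3 ketone being shielded by the adjacent gem-dimethyl group.

**Step 9**
Reactants: 15 C7 tosylhydrazone of 14
Product: 18 target ether (5R,9R,10S), via boryl hydrazine 16 (not isolated), via allylic diazene 17 (not isolated)
Conditions: catecholborane (1.5 equiv), CHCl3, 0 °C; then NaOAc·3H2O, 60 °C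
Reagents that add atoms: none
Why: Kabalka–Myers reductive transposition: axial (α-face) hydride delivery to the C=N gives the 7β-hydrazine, loss of sulfinate gives the allylic diazene, and its suprafacial [1,5]-sigmatropic hydrogen shift (retro-ene, loss of N2) forms the C9–H bond on the β face (cis to the C10 methyl) while moving the alkene to C7=C8, so the CH2OAr group ends α (9R).

**Compound list**
1 | (R)-(−)-carvone, (5R)-2-methyl-5-(prop-1-en-2-yl)cyclohex-2-en-1-one | CC1=CC[C@@H](C(C)=C)CC1=O | starting material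
2 | lithium cross-conjugated dienolate of 1 (O–Li on C1, C1=C6 and C2=C3, C5 unchanged) | CC1=CC[C@@H](C(C)=C)C=C1O[Li] | intermediate
3 | 6-methylcarvone, (5R)-2,6-dimethyl-5-(prop-1-en-2-yl)cyclohex-2-en-1-one, C6 epimer mixture | CC1=CC[C@@H](C(C)=C)C(C)C1=O | intermediate
4 | lithium enolate of 3 (O–Li on C1, tetrasubstituted C1=C6, C2=C3) | CC1=CC[C@@H](C(C)=C)C(C)=C1O[Li] | intermediate
5 | (5S,6S)-2,6-dimethyl-6-(prop-2-en-1-yl)-5-(prop-1-en-2-yl)cyclohex-2-en-1-one (allyl trans, methyl cis to isopropenyl) | CC1=CC[C@@H](C(C)=C)[C@](C)(CC=C)C1=O | intermediate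
6 | 3-[(1S,6S)-1,3-dimethyl-2-oxo-6-(prop-1-en-2-yl)cyclohex-3-en-1-yl]propanal | CC1=CC[C@@H](C(C)=C)[C@](C)(CCC=O)C1=O | intermediate
7 | (4aS,8aS)-6-hydroxy-2,5,5,8a-tetramethyl-4a,5,6,7,8,8a-hexahydronaphthalen-1(4H)-one (3ξ-hydroxy-11-nordrim-7-en-9-one; 5α-H, 10β-CH3; C3 epimers) | CC1=CC[C@H]2C(C)(C)C(O)CC[C@]2(C)C1=O | intermediate
8 | betaine of 7: 9β-oxido-9α-[(dimethylsulfonio)methyl] adduct (drawn as zwitterion) | CC1=CC[C@H]2C(C)(C)C(O)CC[C@]2(C)[C@]1([O-])C[S+](C)C | intermediate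
9 | 9,11-epoxydrim-7-en-3ξ-ol (spiro-oxirane at C9, CH2 α, O β; 5α-H, 10β-CH3) | CC1=CC[C@H]2C(C)(C)C(O)CC[C@]2(C)[C@]1(O3)C3 | intermediate
10 | umbelliferone, 7-hydroxy-2H-chromen-2-one | Oc1ccc2ccc(=O)oc2c1 | starting material
11 | 7-[(3ξ,9β-dihydroxydrim-7-en-11-yl)oxy]-2H-chromen-2-one | CC1=CC[C@H]2C(C)(C)C(O)CC[C@]2(C)[C@]1(O)COc1ccc2ccc(=O)oc2c1 | intermediate
12 | 9β-(hydrogen chromate) ester of the tertiary allylic alcohol (drawn with C3 already a ketone) | CC1=CC[C@H]2C(C)(C)C(=O)CC[C@]2(C)[C@]1(O[Cr](=O)(=O)O)COc1ccc2ccc(=O)oc2c1 | intermediate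
13 | 7β-(hydrogen chromate) ester of 7-[(7-hydroxy-3-oxodrim-8-en-11-yl)oxy]coumarin | CC1=C(COc2ccc3ccc(=O)oc3c2)[C@@]4(C)CCC(=O)C(C)(C)[C@@H]4C[C@@H]1O[Cr](=O)(=O)O | intermediate
14 | 7-{[(4aR,8aS)-2,5,5,8a-tetramethyl-3,6-dioxo-3,4,4a,5,6,7,8,8a-octahydronaphthalen-1-yl]methoxy}-2H-chromen-2-one (11-aryloxydrim-8-ene-3,7-dione) | CC1=C(COc2ccc3ccc(=O)oc3c2)[C@@]4(C)CCC(=O)C(C)(C)[C@@H]4CC1=O | intermediate
15 | C7 N-tosylhydrazone of 14 | CC1=C(COc2ccc3ccc(=O)oc3c2)[C@@]4(C)CCC(=O)C(C)(C)[C@@H]4CC1=NNS(=O)(=O)c1ccc(C)cc1 | intermediate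
16 | 7β-[N-(1,3,2-benzodioxaborol-2-yl)-N'-tosylhydrazino]-11-aryloxydrim-8-en-3-one (7α-H) | CC1=C(COc2ccc3ccc(=O)oc3c2)[C@@]4(C)CCC(=O)C(C)(C)[C@@H]4C[C@@H]1N(NS(=O)(=O)c5ccc(C)cc5)B6Oc7ccccc7O6 | intermediate
17 | 7β-diazenyl-11-aryloxydrim-8-en-3-one (allylic diazene) | CC1=C(COc2ccc3ccc(=O)oc3c2)[C@@]4(C)CCC(=O)C(C)(C)[C@@H]4C[C@@H]1N=N | intermediate
18 | 7-{[(1R,4aR,8aS)-2,5,5,8a-tetramethyl-6-oxo-1,4,4a,5,6,7,8,8a-octahydronaphthalen-1-yl]methoxy}-2H-chromen-2-one | CC1=CC[C@H]2C(C)(C)C(=O)CC[C@]2(C)[C@@H]1COc1ccc2ccc(=O)oc2c1 | target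

**Totals**
Total step count: 9. Longest linear sequence: 9 steps, from (R)-carvone 1; umbelliferone 10 enters at step 6.

**Steps most likely to fail, with fallbacks**

Step 4 is the least secure: radical addition to an aldehyde is reversible, and simple reduction of the isopropenyl group may win. The fallback sets out from 6. Iodine in aqueous ammonia/THF converts the aldehyde into 3-[(1S,6S)-1,3-dimethyl-2-oxo-6-(prop-1-en-2-yl)cyclohex-3-en-1-yl]propanenitrile F1. The same Fe(acac)3/PhSiH3 conditions then cyclise the tertiary radical onto the nitrile, giving the ring A ketimine 3-imino-11-nordrim-7-en-9-one F2, which is hydrolysed on acidic work-up to 11-nordrim-7-ene-3,9-dione F3. NaBH4 in MeOH/CH2Cl2 at −78 °C reduces only the saturated C3 ketone and not the hindered conjugated one, and the route is rejoined at 7.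

Step 9 carries the stereochemical risk: C9 depends on α-face hydride delivery at C7, and catecholborane may also touch the C3 ketone. The fallback sets out from 14 and places the C9 hydrogen by palladium-mediated hydride transfer instead. Luche reduction (NaBH4, CeCl3·7H2O, MeOH, −78 °C) gives the equatorial allylic alcohol 7-[(7β-hydroxy-3-oxodrim-8-en-11-yl)oxy]coumarin F4. Mitsunobu inversion with formic acid (PPh3, DIAD, THF) gives the 7α-formate 7-[(7α-formyloxy-3-oxodrim-8-en-11-yl)oxy]coumarin F5. Pd(OAc)2/PBu3 in refluxing dioxane then ionises the formate with inversion and delivers hydride from the palladium-bearing β face to the more substituted allyl terminus C9, which gives 18 directly.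

Step 3 may suffer from ketone-directed Markovnikov oxidation to the methyl ketone. The fallback sets out from 5. Dicyclohexylborane (THF, 0 °C) hydroborates only the monosubstituted alkene to give the B-(3-substituted propyl)dicyclohexylborane F6. NaBO3·4H2O oxidises it to (5S,6S)-6-(3-hydroxypropyl)-2,6-dimethyl-5-(prop-1-en-2-yl)cyclohex-2-en-1-one F7, and Dess–Martin periodinane returns the route to 6.

**Further compounds**
F1 | step 4 | 3-[(1S,6S)-1,3-dimethyl-2-oxo-6-(prop-1-en-2-yl)cyclohex-3-en-1-yl]propanenitrile | CC1=CC[C@@H](C(C)=C)[C@](C)(CCC#N)C1=O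
F2 | step 4 | 3-imino-11-nordrim-7-en-9-one (5α-H, 10β-CH3) | CC1=CC[C@H]2C(C)(C)C(=N)CC[C@]2(C)C1=O
F3 | step 4 | 11-nordrim-7-ene-3,9-dione (5α-H, 10β-CH3) | CC1=CC[C@H]2C(C)(C)C(=O)CC[C@]2(C)C1=O
F4 | step 9 | 7-[(7β-hydroxy-3-oxodrim-8-en-11-yl)oxy]-2H-chromen-2-one | CC1=C(COc2ccc3ccc(=O)oc3c2)[C@@]4(C)CCC(=O)C(C)(C)[C@@H]4C[C@@H]1O
F5 | step 9 | 7-[(7α-formyloxy-3-oxodrim-8-en-11-yl)oxy]-2H-chromen-2-one | CC1=C(COc2ccc3ccc(=O)oc3c2)[C@@]4(C)CCC(=O)C(C)(C)[C@@H]4C[C@H]1OC=O
F6 | step 3 | dicyclohexyl{3-[(1S,6S)-1,3-dimethyl-2-oxo-6-(prop-1-en-2-yl)cyclohex-3-en-1-yl]propyl}borane | CC1=CC[C@@H](C(C)=C)[C@](C)(CCCB(C2CCCCC2)C2CCCCC2)C1=O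
F7 | step 3 | (5S,6S)-6-(3-hydroxypropyl)-2,6-dimethyl-5-(prop-1-en-2-yl)cyclohex-2-en-1-one | CC1=CC[C@@H](C(C)=C)[C@](C)(CCCO)C1=O
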